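Cuts: with the O-protecting groups off, ring C is opened at O1–C2 and C4–C4a (aryl 1,1-dimethylpropargyl ether). Ring B is taken apart at C4a–C8a, C5–C6 and C8–C8a (cyclobutenone + ethoxyacetylene), and the four-membered ring at its two ketene–alkyne bonds. Ring A loses its C5' side chain and its C1' acyl group.
Enabling feature: ring B is a hexasubstituted benzene whose oxygens on C5, C7 and C8a alternate with carbons on C4a, C6 (methyl) and C8 (bridge CH2). Only the C8a oxygen, para to the C6 methyl, belongs to ring C. A vinylketene benzannulation turns the ketene carbonyl into exactly this oxygen, giving the one free phenol next to the one ring C–H (C4a).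
Forward order: ring A comes from 2-methylphloroglucinol and is filled up (acyl, OMe, CHO, two OBn). The aldehyde is grown to a propanoyl chloride, whose ketene closes the cyclobutenone on the future bridge carbon. Ring B is then annulated, ring C closes last, and the silyl, benzyl and ethyl ethers are removed.
Stereochemistry: the single center is bought as (R)-2-methylbutanoic acid and only carried along. It never meets a strong base, and the transient centers made on the way are erased by aromatisation or oxidation.

Key step: step 10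

Notation: rings B and C carry chromanone numbers (O1 to C8a) and ring A carries primed numbers (C1' acyl, C3' methyl, C4' methoxy, C5' bridge); Ar stands for 2,4-bis(benzyloxy)-6-methoxy-5-methyl-3-[(2R)-2-methylbutanoyl]phenyl, the protected ring A bonded through C5'.
Assumption: (R)-2-methylbutanoic acid of high enantiomeric purity, propyne (THF solution), ethoxyacetylene (hexane solution) and 3-chloro-3-methylbut-1-yne are taken as commercial; centers that are erased later (the sp3 ring carbon of the cyclobutenone, the carbinol carbon of the chromanol) are left undefined in the SMILES.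

Step 1
Reactants: 1 (R)-2-methylbutanoic acid
Product: 2 (R)-2-methylbutanoyl chloride
Conditions: (COCl)2, DMF (cat.), CH2Cl2, 0 °C to rt
Reagents that add atoms: oxalyl chloride, O=C(Cl)C(=O)Cl
Why: Acid chloride formation with oxalyl chloride under DMF catalysis is base-free and mild, so neither ketene formation nor enolisation can racemise the α-center.

Step 2
Reactants: 2 (R)-2-methylbutanoyl chloride; 3 2-methylbenzene-1,3,5-triol
Product: 4 (2R)-2-methyl-1-(2,4,6-trihydroxy-3-methylphenyl)butan-1-one
Conditions: AlCl3 (4 equiv), CH2Cl2/PhNO2, 0 °C to rt; then 1 M HCl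
Reagents that add atoms: none
Why: Friedel–Crafts C-acylation takes one of the two equivalent free positions of the very electron-rich triol (any O-acyl product undergoes Fries rearrangement under AlCl3), the first acyl group blocks a second acylation, and working at or below room temperature limits enolisation of the aluminium-bound ketone so the R center is kept.

Step 3
Reactants: 4 (2R)-2-methyl-1-(2,4,6-trihydroxy-3-methylphenyl)butan-1-one
Product: 5 (2R)-1-(2,6-dihydroxy-4-methoxy-3-methylphenyl)-2-methylbutan-1-one
Conditions: Me2SO4 (1.0 equiv), K2CO3 (1.0 equiv), acetone, rt to 40 °C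
Reagents that add atoms: dimethyl sulfate, COS(=O)(=O)OC
Why: Williamson-type O-methylation with one equivalent of base and of a hard electrophile should go to the C4' hydroxyl, which is para to the ketone and the most acidic, while the C2' and C6' hydroxyls are held in hydrogen bonds to the carbonyl oxygen; the phenoxide form of the ketone does not enolise, which shields the stereocenter.

Step 4
Reactants: 5 (2R)-1-(2,6-dihydroxy-4-methoxy-3-methylphenyl)-2-methylbutan-1-one
Product: 7 2,4-dihydroxy-6-methoxy-5-methyl-3-[(2R)-2-methylbutanoyl]benzaldehyde, via aryl iminium chloride 6 (not isolated)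
Conditions: POCl3, DMF, EtOAc, 0 °C to rt; then H2O, 40 °C
Reagents that add atoms: N,N-dimethylformamide, CN(C)C=O; water, O
Why: Vilsmeier–Haack formylation can only attack C5', the one unsubstituted ring carbon, which three oxygen substituents still activate, and hydrolysis of iminium salt 6 releases the aldehyde.

Step 5
Reactants: 7 2,4-dihydroxy-6-methoxy-5-methyl-3-[(2R)-2-methylbutanoyl]benzaldehyde
Product: 8 2,4-bis(benzyloxy)-6-methoxy-5-methyl-3-[(2R)-2-methylbutanoyl]benzaldehyde (ArCHO)
Conditions: BnBr (2.5 equiv), K2CO3, DMF, 50 °C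
Reagents that add atoms: benzyl bromide, BrCc1ccccc1
Why: Williamson benzylation of the two chelated phenols should stay on oxygen because every ring carbon is substituted and two carbonyl groups withdraw charge, and K2CO3 is too weak to deprotonate the α-carbon of the hindered ketone.

Step 6
Reactants: 8 ArCHO; 9 Meldrum's acid (2,2-dimethyl-1,3-dioxane-4,6-dione)
Product: 12 3-Ar-propanoic acid, via arylidene Meldrum's acid 10 (not isolated), via arylmethyl Meldrum's acid 11 (not isolated)
Conditions: HCO2H/Et3N (5:2), 95 °C; then 1 M HCl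
Reagents that add atoms: none
Why: Knoevenagel condensation (10), conjugate hydride transfer from formate to the highly electrophilic alkylidene malonate (11) and hydrolytic decarboxylation add two carbons in one pot without a hydrogenation catalyst, so the benzyl ethers and the di-ortho-substituted ketone are left alone.

Step 7
Reactants: 12 3-Ar-propanoic acid
Product: 13 3-Ar-propanoyl chloride
Conditions: (COCl)2, DMF (cat.), CH2Cl2, 0 °C to rt; used crude at once
Reagents that add atoms: oxalyl chloride, O=C(Cl)C(=O)Cl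
Why: Standard acid chloride formation needs no Lewis acid, and immediate use leaves the neighbouring ether oxygens no time to attack the acyl chloride.

Step 8
Reactants: 14 propyne
Product: 17 1-(triisopropylsilyloxy)prop-1-yne, via 1-propynyllithium 15 (not isolated), via lithium prop-1-yn-1-olate 16 (not isolated)
Conditions: n-BuLi, THF, −78 °C; t-BuOOLi (from t-BuOOH and LiN(SiMe3)2), −78 to 0 °C; i-Pr3SiOTf, −78 to 0 °C
Reagents that add atoms: tert-butyl hydroperoxide, CC(C)(C)OO; triisopropylsilyl trifluoromethanesulfonate, CC(C)[Si](OS(=O)(=O)C(F)(F)F)(C(C)C)C(C)C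
Why: Oxidation of a lithium acetylide with lithium tert-butyl peroxide is the established route to ynolates, and the bulky silyl triflate traps ynolate 16 on oxygen rather than on carbon to give the stable silyl ynol ether.

Step 9
Reactants: 13 3-Ar-propanoyl chloride; 17 1-(triisopropylsilyloxy)prop-1-yne
Product: 19 4-(Ar-methyl)-2-methyl-3-(triisopropylsilyloxy)cyclobut-2-en-1-one (both epimers at C4), via monoalkylketene 18 (not isolated)
Conditions: Et3N (1.5 equiv), 17 (2.5 equiv), CH2Cl2, 13 added over 6 h, rt to 40 °C; filtration through Et3N-washed silica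
Reagents that add atoms: none
Why: Dehydrochlorination gives ketene 18, which enters the known ketene–siloxyalkyne (2+2) cycloaddition with the methyl-bearing alkyne carbon attacking the ketene carbonyl carbon, so methyl ends on C2 and silyloxy on C3 next to the Ar-methyl-bearing sp3 carbon; that new center forms without control, which does not matter because it becomes aromatic C8.

Step 10
Reactants: 19 4-(Ar-methyl)-2-methyl-3-(triisopropylsilyloxy)cyclobut-2-en-1-one; 20 ethoxyacetylene
Product: 25 2-(Ar-methyl)-5-ethoxy-4-methyl-3-(triisopropylsilyloxy)phenol, via siloxy vinylketene 21 (not isolated), via 4-alkenylcyclobutenone 22 (not isolated), via dienylketene 23 (not isolated), via cyclohexadienone 24 (not isolated)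
Conditions: 20 (5 equiv, in portions), toluene, sealed tube, 80 to 110 °C
Reagents that add atoms: none
Why: Heating opens 19 by a conrotatory four-electron electrocyclic reaction, the Ar-methyl group on the sp3 carbon turning outward, to siloxy vinylketene 21, whose ketene carbonyl carbon is attacked by the nucleophilic CH terminus of 20; (2+2) closure gives 22 and with it the C4a–C8a and C5–C6 bonds. A second four-electron opening gives dienylketene 23, and its disrotatory six-electron electrocyclisation joins C8 to C8a, closing ring B as a six-membered carbocycle (24) that tautomerises to phenol 25. The closest known reaction type is the Danheiser benzannulation of cyclobutenones with alkoxyalkynes, in which 3-alkoxycyclobutenones of the kind of 22 are themselves the species that open on heating, so the 3-silyloxy group of 19 should be tolerated. No stereocenter is created, since the sp3 center of 19 and the quaternary center of 22 vanish on aromatisation, and the neutral medium leaves the remote R center untouched. The selectivity needed is the orientation of the ketene–alkyne cycloaddition, and the polarisation of the ynol ether secures it: ethoxy lands on C5 beside the C6 methyl, hydrogen on C4a, and the former ketene oxygen is the only free hydroxyl, on C8a. The bath stays at or below 110 °C and 20 is fed in portions because it slowly loses ethylene by a retro-ene reaction at higher temperature.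

Step 11
Reactants: 25 2-(Ar-methyl)-5-ethoxy-4-methyl-3-(triisopropylsilyloxy)phenol; 26 3-chloro-3-methylbut-1-yne
Product: 27 2-methylbut-3-yn-2-yl ether of 25 (ether oxygen on C8a)
Conditions: DBU, CuCl2·2H2O (1 mol %), MeCN, 0 °C to rt
Reagents that add atoms: none
Why: Copper-catalysed O-propargylation of phenols with tertiary propargylic halides proceeds through a copper-stabilised propargylic cation at 0 °C, and 25 offers a single free hydroxyl.

Step 12
Reactants: 27 2-methylbut-3-yn-2-yl ether of 25
Product: 30 8-(Ar-methyl)-5-ethoxy-2,2,6-trimethyl-7-(triisopropylsilyloxy)-2H-chromene, via ortho-allenylphenol 28 (not isolated), via ortho-quinone methide 29 (not isolated)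
Conditions: o-xylene, 140 °C
Reagents that add atoms: none
Why: The aromatic propargyl Claisen rearrangement can only reach C4a (C8 is blocked) and forms C4–C4a, after which 28 undergoes a 1,5-hydrogen shift to 29 and an oxa-6π electrocyclisation re-forms O1–C2 and closes ring C under neutral conditions.

Step 13
Reactants: 30 8-(Ar-methyl)-5-ethoxy-2,2,6-trimethyl-7-(triisopropylsilyloxy)-2H-chromene
Product: 31 8-(Ar-methyl)-5-ethoxy-2,2,6-trimethyl-7-(triisopropylsilyloxy)chroman-4-ol (both epimers at C4)
Conditions: Mn(dpm)3 (10 mol %, dpm = dipivaloylmethanate), PhSiH3, O2 (1 atm), i-PrOH/CH2Cl2, 0 °C to rt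
Reagents that add atoms: dioxygen, O=O
Why: In the Mukaiyama hydration, hydrogen-atom transfer to C3 gives the benzylic C4 radical, which O2 captures and the silane reduces to the Markovnikov alcohol; the new center needs no control because it is oxidised next, and any ketone formed directly converges in step 14.

Step 14
Reactants: 31 8-(Ar-methyl)-5-ethoxy-2,2,6-trimethyl-7-(triisopropylsilyloxy)chroman-4-ol
Product: 32 8-(Ar-methyl)-5-ethoxy-2,2,6-trimethyl-7-(triisopropylsilyloxy)chroman-4-one
Conditions: Dess–Martin periodinane, CH2Cl2, 0 °C to rt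
Reagents that add atoms: none
Why: Dess–Martin oxidation of the only hydroxyl group, a benzylic secondary alcohol, is essentially neutral and spares the silyl, benzyl and alkyl ethers and the diarylmethane.

Step 15
Reactants: 32 8-(Ar-methyl)-5-ethoxy-2,2,6-trimethyl-7-(triisopropylsilyloxy)chroman-4-one
Product: 33 8-(Ar-methyl)-5-ethoxy-7-hydroxy-2,2,6-trimethylchroman-4-one
Conditions: Bu4NF, AcOH, THF, 0 °C to rt
Reagents that add atoms: none
Why: Fluoride cleaves the aryl silyl ether, and acetic acid buffers the medium so that neither retro-oxa-Michael opening of ring C nor enolisation next to the R center can set in.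

Step 16
Reactants: 33 8-(Ar-methyl)-5-ethoxy-7-hydroxy-2,2,6-trimethylchroman-4-one
Product: 34 8-({2,4-dihydroxy-6-methoxy-5-methyl-3-[(2R)-2-methylbutanoyl]phenyl}methyl)-5,7-dihydroxy-2,2,6-trimethylchroman-4-one (CNP0303209.1)
Conditions: BCl3 (8 equiv), pentamethylbenzene (4 equiv), CH2Cl2, −78 to 0 °C; then H2O
Reagents that add atoms: none
Why: BCl3 with pentamethylbenzene as cation trap removes both benzyl ethers at −78 °C, and on warming the boron chelate between the C4 carbonyl and the C5 oxygen directs the known dealkylation of an ortho-carbonyl aryl ether onto the ethyl group, whereas the C4' methyl ether is para to its ketone, cannot chelate and should resist BCl3 at 0 °C.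

Compound list
1 | (R)-2-methylbutanoic acid | CC[C@@H](C)C(=O)O | starting material
2 | (R)-2-methylbutanoyl chloride | CC[C@@H](C)C(=O)Cl | intermediate
3 | 2-methylbenzene-1,3,5-triol | Cc1c(O)cc(O)cc1O | starting material
4 | (2R)-2-methyl-1-(2,4,6-trihydroxy-3-methylphenyl)butan-1-one | CC[C@@H](C)C(=O)c1c(O)c(C)c(O)cc1O | intermediate
5 | (2R)-1-(2,6-dihydroxy-4-methoxy-3-methylphenyl)-2-methylbutan-1-one | CC[C@@H](C)C(=O)c1c(O)c(C)c(OC)cc1O | intermediate
6 | {2,4-dihydroxy-6-methoxy-5-methyl-3-[(2R)-2-methylbutanoyl]phenyl}methylidene(dimethyl)ammonium chloride | CC[C@@H](C)C(=O)c1c(O)c(C)c(OC)c(C=[N+](C)C)c1O.[Cl-] | intermediate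
7 | 2,4-dihydroxy-6-methoxy-5-methyl-3-[(2R)-2-methylbutanoyl]benzaldehyde | CC[C@@H](C)C(=O)c1c(O)c(C)c(OC)c(C=O)c1O | intermediate
8 | 2,4-bis(benzyloxy)-6-methoxy-5-methyl-3-[(2R)-2-methylbutanoyl]benzaldehyde | CC[C@@H](C)C(=O)c1c(OCc2ccccc2)c(C)c(OC)c(C=O)c1OCc1ccccc1 | intermediate
9 | Meldrum's acid (2,2-dimethyl-1,3-dioxane-4,6-dione) | CC1(C)OC(=O)CC(=O)O1 | starting material
10 | 5-(Ar-methylidene)-2,2-dimethyl-1,3-dioxane-4,6-dione | CC[C@@H](C)C(=O)c1c(OCc2ccccc2)c(C)c(OC)c(C=C2C(=O)OC(C)(C)OC2=O)c1OCc1ccccc1 | intermediate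
11 | 5-(Ar-methyl)-2,2-dimethyl-1,3-dioxane-4,6-dione | CC[C@@H](C)C(=O)c1c(OCc2ccccc2)c(C)c(OC)c(CC2C(=O)OC(C)(C)OC2=O)c1OCc1ccccc1 | intermediate
12 | 3-Ar-propanoic acid | CC[C@@H](C)C(=O)c1c(OCc2ccccc2)c(C)c(OC)c(CCC(=O)O)c1OCc1ccccc1 | intermediate
13 | 3-Ar-propanoyl chloride | CC[C@@H](C)C(=O)c1c(OCc2ccccc2)c(C)c(OC)c(CCC(=O)Cl)c1OCc1ccccc1 | intermediate
14 | propyne | CC#C | starting material
15 | 1-propynyllithium | CC#C[Li] | intermediate
16 | lithium prop-1-yn-1-olate | CC#C[O-].[Li+] | intermediate
17 | 1-(triisopropylsilyloxy)prop-1-yne | CC#CO[Si](C(C)C)(C(C)C)C(C)C | intermediate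
18 | 3-Ar-prop-1-en-1-one (ArCH2CH=C=O) | CC[C@@H](C)C(=O)c1c(OCc2ccccc2)c(C)c(OC)c(CC=C=O)c1OCc1ccccc1 | intermediate
19 | 4-(Ar-methyl)-2-methyl-3-(triisopropylsilyloxy)cyclobut-2-en-1-one, both epimers at C4 | CC[C@@H](C)C(=O)c1c(OCc2ccccc2)c(C)c(OC)c(CC2C(=O)C(C)=C2O[Si](C(C)C)(C(C)C)C(C)C)c1OCc1ccccc1 | intermediate
20 | ethoxyacetylene | C#COCC | starting material
21 | (3Z)-5-Ar-2-methyl-3-(triisopropylsilyloxy)penta-1,3-dien-1-one | CC[C@@H](C)C(=O)c1c(OCc2ccccc2)c(C)c(OC)c(C/C=C(\O[Si](C(C)C)(C(C)C)C(C)C)C(C)=C=O)c1OCc1ccccc1 | intermediate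
22 | 4-[(1Z)-3-Ar-1-(triisopropylsilyloxy)prop-1-enyl]-3-ethoxy-4-methylcyclobut-2-en-1-one, both epimers at C4 | CC[C@@H](C)C(=O)c1c(OCc2ccccc2)c(C)c(OC)c(C/C=C(\O[Si](C(C)C)(C(C)C)C(C)C)C2(C)C(=O)C=C2OCC)c1OCc1ccccc1 | intermediate
23 | (3E,5Z)-7-Ar-3-ethoxy-4-methyl-5-(triisopropylsilyloxy)hepta-1,3,5-trien-1-one | CC[C@@H](C)C(=O)c1c(OCc2ccccc2)c(C)c(OC)c(C/C=C(\O[Si](C(C)C)(C(C)C)C(C)C)/C(C)=C(/OCC)C=C=O)c1OCc1ccccc1 | intermediate
24 | 6-(Ar-methyl)-3-ethoxy-4-methyl-5-(triisopropylsilyloxy)cyclohexa-2,4-dien-1-one | CC[C@@H](C)C(=O)c1c(OCc2ccccc2)c(C)c(OC)c(CC2C(=O)C=C(OCC)C(C)=C2O[Si](C(C)C)(C(C)C)C(C)C)c1OCc1ccccc1 | intermediate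
25 | 2-(Ar-methyl)-5-ethoxy-4-methyl-3-(triisopropylsilyloxy)phenol | CC[C@@H](C)C(=O)c1c(OCc2ccccc2)c(C)c(OC)c(Cc2c(O[Si](C(C)C)(C(C)C)C(C)C)c(C)c(OCC)cc2O)c1OCc1ccccc1 | intermediate
26 | 3-chloro-3-methylbut-1-yne | CC(C)(Cl)C#C | starting material
27 | 2-methylbut-3-yn-2-yl ether of 25 | CC[C@@H](C)C(=O)c1c(OCc2ccccc2)c(C)c(OC)c(Cc2c(O[Si](C(C)C)(C(C)C)C(C)C)c(C)c(OCC)cc2OC(C)(C)C#C)c1OCc1ccccc1 | intermediate
28 | 2-(Ar-methyl)-5-ethoxy-4-methyl-6-(3-methylbuta-1,2-dienyl)-3-(triisopropylsilyloxy)phenol | CC[C@@H](C)C(=O)c1c(OCc2ccccc2)c(C)c(OC)c(Cc2c(O[Si](C(C)C)(C(C)C)C(C)C)c(C)c(OCC)c(C=C=C(C)C)c2O)c1OCc1ccccc1 | intermediate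
29 | 2-(Ar-methyl)-5-ethoxy-4-methyl-6-(3-methylbut-2-enylidene)-3-(triisopropylsilyloxy)cyclohexa-2,4-dien-1-one, side chain cis to the carbonyl group | CC[C@@H](C)C(=O)c1c(OCc2ccccc2)c(C)c(OC)c(CC2=C(O[Si](C(C)C)(C(C)C)C(C)C)C(C)=C(OCC)/C(=C/C=C(C)C)C2=O)c1OCc1ccccc1 | intermediate
30 | 8-(Ar-methyl)-5-ethoxy-2,2,6-trimethyl-7-(triisopropylsilyloxy)-2H-chromene | CC[C@@H](C)C(=O)c1c(OCc2ccccc2)c(C)c(OC)c(Cc2c(O[Si](C(C)C)(C(C)C)C(C)C)c(C)c(OCC)c3c2OC(C)(C)C=C3)c1OCc1ccccc1 | intermediate
31 | 8-(Ar-methyl)-5-ethoxy-2,2,6-trimethyl-7-(triisopropylsilyloxy)chroman-4-ol, both epimers at C4 | CC[C@@H](C)C(=O)c1c(OCc2ccccc2)c(C)c(OC)c(Cc2c(O[Si](C(C)C)(C(C)C)C(C)C)c(C)c(OCC)c3c2OC(C)(C)CC3O)c1OCc1ccccc1 | intermediate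
32 | 8-(Ar-methyl)-5-ethoxy-2,2,6-trimethyl-7-(triisopropylsilyloxy)chroman-4-one | CC[C@@H](C)C(=O)c1c(OCc2ccccc2)c(C)c(OC)c(Cc2c(O[Si](C(C)C)(C(C)C)C(C)C)c(C)c(OCC)c3c2OC(C)(C)CC3=O)c1OCc1ccccc1 | intermediate
33 | 8-(Ar-methyl)-5-ethoxy-7-hydroxy-2,2,6-trimethylchroman-4-one | CC[C@@H](C)C(=O)c1c(OCc2ccccc2)c(C)c(OC)c(Cc2c(O)c(C)c(OCC)c3c2OC(C)(C)CC3=O)c1OCc1ccccc1 | intermediate
34 | 8-({2,4-dihydroxy-6-methoxy-5-methyl-3-[(2R)-2-methylbutanoyl]phenyl}methyl)-5,7-dihydroxy-2,2,6-trimethylchroman-4-one | CC[C@@H](C)C(=O)c1c(O)c(C)c(OC)c(Cc2c(O)c(C)c(O)c3c2OC(C)(C)CC3=O)c1O | target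

Total steps: 16. Longest linear sequence: 15 (steps 1 to 7 and 9 to 16, counted from 1); step 8 is the side branch.

Steps most likely to fail

Step 10 (benzannulation). The vinylogous silyl ester resonance of 19 may raise the ring-opening temperature into the range where the ynol ether fragments by a retro-ene reaction. The alkyne would then be lost before it is captured. The phenol may also be acylated by the vinylketene as it forms. The fallback makes ring B separately and joins it through the methylene carbon; it sets out from 5 and 3 and comes back at 34. Aminomethylation of 5 at C5' with Eschenmoser's salt (CH2Cl2, rt) should give the Mannich base (2R)-1-{3-[(dimethylamino)methyl]-2,6-dihydroxy-4-methoxy-5-methylphenyl}-2-methylbutan-1-one F1. Condensation of 3 with 3-methylbut-2-enoic acid in MeSO3H/P2O5 at 70 °C (Friedel–Crafts acylation, then oxa-Michael closure) should give 5,7-dihydroxy-2,2,6-trimethylchroman-4-one F2. Ring closure onto the other ortho hydroxyl competes in that condensation and would call for chromatographic separation. Heating F1 with F2 in dioxane at 100 °C expels dimethylamine to give the ring A ortho-quinone methide F3. C8 of F2, its only free ring carbon, traps F3 to give 34 directly.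

Step 9 (ketene–siloxyalkyne cycloaddition). Amine-promoted dimerisation of the monoalkylketene may outrun its capture, and the vinylogous silyl ester may lose its silyl group on isolation. The fallback releases the same ketene slowly and without base by a retro-ene reaction; it sets out from 8 and comes back at 19.
- Reduction of the aldehyde with NaBH4 (MeOH/THF, 0 °C), which leaves the hindered ketone, should give the benzylic alcohol ArCH2OH F4.
- An Appel reaction (CBr4, PPh3, CH2Cl2, 0 °C) should give the benzylic bromide ArCH2Br F5.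
- Alkylation of lithium tert-butoxyacetylide (THF/DMPU, −78 to −20 °C) should give the tert-butyl ynol ether 1-Ar-3-tert-butoxyprop-2-yne F6. The shielded, α-branched ketone should be neither attacked nor deprotonated in this step.
- Heating F6 with 17 in toluene at 80 °C expels 2-methylpropene and releases 18 at a low stationary concentration with no amine present. The (2+2) cycloaddition to 19 then has only the siloxyalkyne as partner.

Step 11 (O-propargylation). The phenol sits beside the very bulky Ar-methyl group, so ether formation with a tertiary electrophile may be slower than loss of HCl from the chloride. The fallback forms the carbon–carbon bond first; it sets out from 25 and comes back at 30, bypassing 27. Condensation of 25 with 3-methylbut-2-enal under ethylenediammonium diacetate catalysis (xylene, reflux) attacks through C4a and loses water to give the same ortho-quinone methide 29. This closes by oxa-6π electrocyclisation to 30. No compound outside the list is made (F0).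

Further compounds
F1 | step 10 | (2R)-1-{3-[(dimethylamino)methyl]-2,6-dihydroxy-4-methoxy-5-methylphenyl}-2-methylbutan-1-one | CC[C@@H](C)C(=O)c1c(O)c(C)c(OC)c(CN(C)C)c1O
F2 | step 10 | 5,7-dihydroxy-2,2,6-trimethylchroman-4-one | CC1(C)CC(=O)c2c(O)c(C)c(O)cc2O1
F3 | step 10 | 3-hydroxy-5-methoxy-4-methyl-6-methylidene-2-[(2R)-2-methylbutanoyl]cyclohexa-2,4-dien-1-one | CC[C@@H](C)C(=O)C1=C(O)C(C)=C(OC)C(=C)C1=O
F4 | step 9 | (2R)-1-[2,6-bis(benzyloxy)-3-(hydroxymethyl)-4-methoxy-5-methylphenyl]-2-methylbutan-1-one | CC[C@@H](C)C(=O)c1c(OCc2ccccc2)c(C)c(OC)c(CO)c1OCc1ccccc1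
F5 | step 9 | (2R)-1-[2,6-bis(benzyloxy)-3-(bromomethyl)-4-methoxy-5-methylphenyl]-2-methylbutan-1-one | CC[C@@H](C)C(=O)c1c(OCc2ccccc2)c(C)c(OC)c(CBr)c1OCc1ccccc1
F6 | step 9 | (2R)-1-[2,6-bis(benzyloxy)-3-(3-tert-butoxyprop-2-ynyl)-4-methoxy-5-methylphenyl]-2-methylbutan-1-one | CC[C@@H](C)C(=O)c1c(OCc2ccccc2)c(C)c(OC)c(CC#COC(C)(C)C)c1OCc1ccccc1
F0 | step 11 | none | none
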